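Numbering (target, used throughout): C1 quaternary carbinol, C2 CHOBz, C3 CHOH, C4=C5 alkene, C6 CHCl, C7 exocyclic CH2OBz.
Retrosynthetic cuts, in order: O3–Si (protecting group); C6–Cl (HCl taken off, leaving a C1–C6 oxirane); the two benzoyl–O bonds; the oxirane C1–O and C6–O bonds (back to a cyclohexadiene with C1=C6 and C4=C5); C1–C7; last the C2–O bond (inversion), back to a microbial cis-diol.
Enabling feature: the trans C1-OH/C6-Cl pair beside the C4=C5 alkene is the HCl adduct of a vinyl oxirane fused to the six-membered ring at C1–C6, and the parent C1=C6 alkene is allylic to both the ring C2 hydroxyl and the C7 hydroxyl, which can bind a metal peroxide and hold it on one face.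
Forward order: the carbocycle is bought intact as (1S,2S)-3-bromocyclohexa-3,5-diene-1,2-diol; C7 is joined by Stille coupling (step 4); the only ring made is the oxirane (step 5); HCl opens it again (step 7).
Stereochemistry: C3 comes from the starting diol, C2 from a Mitsunobu inversion, C1 and the oxirane face from oxygen delivery syn to C2-OH, and C6 from anti opening of the oxirane by chloride.

Key step: step 5

Step 1
Reactants: 1 (1S,2S)-3-bromocyclohexa-3,5-diene-1,2-diol
Product: 2 (1S,6S)-2-bromo-6-[(tert-butyldimethylsilyl)oxy]cyclohexa-2,4-dien-1-ol (silyl ether on the hydroxyl remote from bromine, the future O3; cis)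
Conditions: TBSCl (1.05 equiv), imidazole, DMF, −10 °C
Reagents that add atoms: tert-butyldimethylsilyl chloride, CC(C)(C)[Si](C)(C)Cl
Why: Imidazole-promoted silyl ether formation should take place at the distal hydroxyl, because the proximal one is crowded and inductively deactivated by the neighbouring vinylic bromine, and no stereocentre is touched.

Step 2
Reactants: 2 (1S,6S)-2-bromo-6-[(tert-butyldimethylsilyl)oxy]cyclohexa-2,4-dien-1-ol
Product: 3 (1R,6S)-2-bromo-6-[(tert-butyldimethylsilyl)oxy]cyclohexa-2,4-dien-1-yl 4-nitrobenzoate (ester and silyl ether trans)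
Conditions: 4-nitrobenzoic acid, PPh3, DIAD, toluene, −30 to 0 °C
Reagents that add atoms: 4-nitrobenzoic acid, OC(=O)c1ccc(cc1)[N+](=O)[O-]
Why: Mitsunobu esterification turns the free allylic carbinol into an oxyphosphonium salt that 4-nitrobenzoate displaces by SN2 with inversion, which converts the cis pattern into the trans C2/C3 pattern of the target, while the electron-poor bromodiene, the weakly basic carboxylate and the low temperature should hold back loss of the activated oxygen towards the arene.

Step 3
Reactants: 3 (1R,6S)-2-bromo-6-[(tert-butyldimethylsilyl)oxy]cyclohexa-2,4-dien-1-yl 4-nitrobenzoate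
Product: 4 (1R,6S)-2-bromo-6-[(tert-butyldimethylsilyl)oxy]cyclohexa-2,4-dien-1-ol (trans)
Conditions: K2CO3 (0.2 equiv), MeOH, 0 °C
Reagents that add atoms: none
Why: Carbonate-catalysed transesterification with methanol cleaves the electron-poor aryl ester at its acyl–O bond, so the inverted carbinol keeps its configuration, the short cold exposure should keep the silyl group from migrating to the neighbouring trans hydroxyl, and no allylic ester is left for zerovalent palladium to ionise in the next step.

Step 4
Reactants: 4 (1R,6S)-2-bromo-6-[(tert-butyldimethylsilyl)oxy]cyclohexa-2,4-dien-1-ol; 5 (tributylstannyl)methanol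
Product: 6 (1S,6S)-6-[(tert-butyldimethylsilyl)oxy]-2-(hydroxymethyl)cyclohexa-2,4-dien-1-ol (trans; free C2-OH and C7-OH, C3 silyl ether in target numbering)
Conditions: Pd(PPh3)4 (5 mol%), 1,4-dioxane, 80 °C; aqueous KF work-up
Reagents that add atoms: (tributylstannyl)methanol 5, CCCC[Sn](CCCC)(CCCC)CO
Why: Stille coupling (oxidative addition of the vinylic C–Br bond to zerovalent palladium, transfer of the hydroxymethyl group from tin, reductive elimination) forms the C1–C7 bond at the bromine-bearing carbon without moving the diene or touching the two stereocentres.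

Step 5
Reactants: 6 (1S,6S)-6-[(tert-butyldimethylsilyl)oxy]-2-(hydroxymethyl)cyclohexa-2,4-dien-1-ol
Product: 7 (1R,2R,3S,6S)-3-[(tert-butyldimethylsilyl)oxy]-1-(hydroxymethyl)-7-oxabicyclo[4.1.0]hept-4-en-2-ol (oxirane oxygen cis to the C2 hydroxyl and trans to the silyl ether)
Conditions: VO(acac)2 (5 mol%), t-BuOOH (1.2 equiv, in decane), CH2Cl2, 0 °C
Reagents that add atoms: tert-butyl hydroperoxide, CC(C)(C)OO
Why: The hydroperoxide oxidises VO(acac)2 from tetravalent to pentavalent vanadium, which takes up the C2 (and C7) alkoxide of 6 and a side-on bound tert-butyl peroxide, and the activated peroxide oxygen is then passed within this vanadate ester to the C1=C6 alkene, both C–O bonds forming in one concerted step. The closest known reaction type is the vanadium-catalysed, hydroxyl-directed epoxidation of cyclic allylic alcohols with alkyl hydroperoxides, which gives syn epoxy alcohols from cyclohex-2-enols. The oxirane, the only ring formed, closes by suprafacial transfer of a single oxygen atom to both alkene carbons (a formal [2+1] addition through a spiro transition state, not an exo or endo cyclisation). Both new stereocentres, C1 and C6, are controlled by the C2 carbinol centre: the metal is anchored on the face of the C2–O bond, so the oxygen should arrive syn to C2-OH and anti to the C3 silyl ether. The step needs site selectivity for C1=C6 over C4=C5 and face selectivity; the first is secured because C1=C6 is trisubstituted and allylic to two free hydroxyls whereas C4=C5 is allylic only to a silyl ether, the second by the vanadate tether, reinforced by the bulk of the C3 silyl ether on the opposite face.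

Step 6
Reactants: 7 (1R,2R,3S,6S)-3-[(tert-butyldimethylsilyl)oxy]-1-(hydroxymethyl)-7-oxabicyclo[4.1.0]hept-4-en-2-ol; 8 benzoyl chloride
Product: 9 [(1S,2R,3S,6S)-2-(benzoyloxy)-3-[(tert-butyldimethylsilyl)oxy]-7-oxabicyclo[4.1.0]hept-4-en-1-yl]methyl benzoate
Conditions: BzCl (3 equiv), Et3N, DMAP (cat.), CH2Cl2, 0 °C to rt
Reagents that add atoms: benzoyl chloride 8, O=C(Cl)c1ccccc1
Why: DMAP-catalysed acylation esterifies the primary C7 and the secondary C2 hydroxyl, the only two free OH groups, with retention at C2, while the amine base keeps the medium non-acidic so that the vinyl oxirane stays closed.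

Step 7
Reactants: 9 [(1S,2R,3S,6S)-2-(benzoyloxy)-3-[(tert-butyldimethylsilyl)oxy]-7-oxabicyclo[4.1.0]hept-4-en-1-yl]methyl benzoate
Product: 10 [(1R,2R,3S,6R)-2-(benzoyloxy)-3-[(tert-butyldimethylsilyl)oxy]-6-chloro-1-hydroxycyclohex-4-en-1-yl]methyl benzoate (C1-OH and C6-Cl trans)
Conditions: HCl (1 M in Et2O, 1.5 equiv), CH2Cl2, −40 °C
Reagents that add atoms: hydrogen chloride, Cl
Why: Acid-promoted SN2 opening of a vinyl oxirane: chloride attacks the protonated epoxide at the allylic carbon C6 from the face opposite to the breaking C6–O bond, so C6 is inverted and the trans C1-OH/C6-Cl pair results, because C1 is quaternary and flanked by two acyloxy-bearing carbons and conjugate attack at C4 is slowed by the adjacent C3–O bond and its bulky silyl group.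

Step 8
Reactants: 10 [(1R,2R,3S,6R)-2-(benzoyloxy)-3-[(tert-butyldimethylsilyl)oxy]-6-chloro-1-hydroxycyclohex-4-en-1-yl]methyl benzoate
Product: 11 [(1R,2R,3S,6R)-2-(benzoyloxy)-6-chloro-1,3-dihydroxycyclohex-4-en-1-yl]methyl benzoate (CNP0326102.1)
Conditions: HF·pyridine, pyridine, THF, 0 °C to rt
Reagents that add atoms: none
Why: Acidic fluoride desilylation breaks only the Si–O bond, so C3 keeps its configuration, and the absence of base avoids benzoyl migration from O2 to O3 and re-closure of the chlorohydrin to the oxirane.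

Compound list
1 | (1S,2S)-3-bromocyclohexa-3,5-diene-1,2-diol | BrC1=CC=C[C@H](O)[C@@H]1O | starting material
2 | (1S,6S)-2-bromo-6-[(tert-butyldimethylsilyl)oxy]cyclohexa-2,4-dien-1-ol | BrC1=CC=C[C@H](O[Si](C)(C)C(C)(C)C)[C@@H]1O | intermediate
3 | (1R,6S)-2-bromo-6-[(tert-butyldimethylsilyl)oxy]cyclohexa-2,4-dien-1-yl 4-nitrobenzoate | BrC1=CC=C[C@H](O[Si](C)(C)C(C)(C)C)[C@H]1OC(=O)c2ccc(cc2)[N+](=O)[O-] | intermediate
4 | (1R,6S)-2-bromo-6-[(tert-butyldimethylsilyl)oxy]cyclohexa-2,4-dien-1-ol | BrC1=CC=C[C@H](O[Si](C)(C)C(C)(C)C)[C@H]1O | intermediate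
5 | (tributylstannyl)methanol | CCCC[Sn](CCCC)(CCCC)CO | starting material
6 | (1S,6S)-6-[(tert-butyldimethylsilyl)oxy]-2-(hydroxymethyl)cyclohexa-2,4-dien-1-ol (same spatial arrangement as 4; the C1 descriptor changes by priority only) | OCC1=CC=C[C@H](O[Si](C)(C)C(C)(C)C)[C@H]1O | intermediate
7 | (1R,2R,3S,6S)-3-[(tert-butyldimethylsilyl)oxy]-1-(hydroxymethyl)-7-oxabicyclo[4.1.0]hept-4-en-2-ol | OC[C@]12O[C@H]1C=C[C@H](O[Si](C)(C)C(C)(C)C)[C@H]2O | intermediate
8 | benzoyl chloride | O=C(Cl)c1ccccc1 | starting material
9 | [(1S,2R,3S,6S)-2-(benzoyloxy)-3-[(tert-butyldimethylsilyl)oxy]-7-oxabicyclo[4.1.0]hept-4-en-1-yl]methyl benzoate (same spatial arrangement as 7; the C1 descriptor changes by priority only) | O=C(OC[C@]12O[C@H]1C=C[C@H](O[Si](C)(C)C(C)(C)C)[C@H]2OC(=O)c3ccccc3)c4ccccc4 | intermediate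
10 | [(1R,2R,3S,6R)-2-(benzoyloxy)-3-[(tert-butyldimethylsilyl)oxy]-6-chloro-1-hydroxycyclohex-4-en-1-yl]methyl benzoate | O=C(OC[C@]1(O)[C@H](Cl)C=C[C@H](O[Si](C)(C)C(C)(C)C)[C@H]1OC(=O)c2ccccc2)c3ccccc3 | intermediate
11 | [(1R,2R,3S,6R)-2-(benzoyloxy)-6-chloro-1,3-dihydroxycyclohex-4-en-1-yl]methyl benzoate | O=C(OC[C@]1(O)[C@H](Cl)C=C[C@H](O)[C@H]1OC(=O)c1ccccc1)c1ccccc1 | target

Total step count: 8
Longest linear sequence: 8 steps (1 to 11)

Steps most likely to fail

Step 2 (inversion on the cyclohexadienol). The activated oxyphosphonium oxygen may be lost by elimination with aromatisation of the ring, or the carboxylate may enter in SN2' fashion, instead of the wanted inversion. The fallback sets out from 1 and moves the inversion to the dihydro series, where aromatisation is impossible.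
- Diimide, made from dipotassium azodicarboxylate (KO2CN=NCO2K) and AcOH in MeOH, should reduce only the disubstituted alkene and give (1S,2S)-3-bromocyclohex-3-ene-1,2-diol F1.
- TBSCl and imidazole should silylate the non-allylic hydroxyl to (1S,6S)-2-bromo-6-[(tert-butyldimethylsilyl)oxy]cyclohex-2-en-1-ol F2.
- Mitsunobu esterification with 4-nitrobenzoic acid should invert the allylic carbinol to (1R,6S)-2-bromo-6-[(tert-butyldimethylsilyl)oxy]cyclohex-2-en-1-yl 4-nitrobenzoate F3.
- Wohl–Ziegler bromination (NBS, AIBN) at the free allylic methylene should give (1R,6S)-2,4-dibromo-6-[(tert-butyldimethylsilyl)oxy]cyclohex-2-en-1-yl 4-nitrobenzoate F4 as a pair of C4 epimers.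
- Dehydrobromination with DBU should restore the second alkene, and the route is rejoined at 3.

Step 7 (chloride opening of the vinyl oxirane). Chloride may add in conjugate fashion at C4, the C7 benzoate carbonyl may take part at C6 and cause acyl migration or cis addition, the ion pair may collapse with retention, or the silyl ether may be lost too early. The fallback sets out from 7 and opens the oxirane before acylation, as a 2,3-epoxy alcohol under titanium chelation control.
- Ti(OiPr)4 with Et2NH·HCl in CH2Cl2 should deliver chloride with inversion to C6, the oxirane carbon remote from the bound C7 and C2 alkoxides, to give (1R,2R,3S,6R)-3-[(tert-butyldimethylsilyl)oxy]-6-chloro-1-(hydroxymethyl)cyclohex-4-ene-1,2-diol F5.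
- Benzoylation of its primary and secondary hydroxyls (BzCl, pyridine, DMAP, 0 °C; the tertiary C1-OH stays free) rejoins the route at 10.

Step 5 (directed epoxidation). With two hydroxyls on vanadium the facial control may be poor, the Lewis-acidic metal may open the vinyl oxirane as it forms, or the dienediol may dehydrate to the arene. The fallback sets out from 6 and uses a single directing hydroxyl and a metal-free oxidant.
- Selective acylation of the primary hydroxyl (BzCl 1.05 equiv, 2,4,6-collidine, CH2Cl2, −78 °C) should give [(5S,6S)-5-[(tert-butyldimethylsilyl)oxy]-6-hydroxycyclohexa-1,3-dien-1-yl]methyl benzoate F6.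
- Hydrogen-bond-directed (Henbest-type) epoxidation with mCPBA and NaHCO3 in CH2Cl2 at 0 °C should oxidise the trisubstituted C1=C6 alkene syn to C2-OH and give [(1R,2R,3S,6S)-3-[(tert-butyldimethylsilyl)oxy]-2-hydroxy-7-oxabicyclo[4.1.0]hept-4-en-1-yl]methyl benzoate F7.
- Benzoylation of the C2 hydroxyl (BzCl, Et3N, DMAP) rejoins the route at 9.

Further compounds
F1 | step 2 | (1S,2S)-3-bromocyclohex-3-ene-1,2-diol | BrC1=CCC[C@H](O)[C@@H]1O
F2 | step 2 | (1S,6S)-2-bromo-6-[(tert-butyldimethylsilyl)oxy]cyclohex-2-en-1-ol | BrC1=CCC[C@H](O[Si](C)(C)C(C)(C)C)[C@@H]1O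
F3 | step 2 | (1R,6S)-2-bromo-6-[(tert-butyldimethylsilyl)oxy]cyclohex-2-en-1-yl 4-nitrobenzoate | BrC1=CCC[C@H](O[Si](C)(C)C(C)(C)C)[C@H]1OC(=O)c2ccc(cc2)[N+](=O)[O-]
F4 | step 2 | (1R,6S)-2,4-dibromo-6-[(tert-butyldimethylsilyl)oxy]cyclohex-2-en-1-yl 4-nitrobenzoate (C4 epimers) | BrC1=CC(Br)C[C@H](O[Si](C)(C)C(C)(C)C)[C@H]1OC(=O)c2ccc(cc2)[N+](=O)[O-]
F5 | step 7 | (1R,2R,3S,6R)-3-[(tert-butyldimethylsilyl)oxy]-6-chloro-1-(hydroxymethyl)cyclohex-4-ene-1,2-diol | OC[C@]1(O)[C@H](Cl)C=C[C@H](O[Si](C)(C)C(C)(C)C)[C@H]1O
F6 | step 5 | [(5S,6S)-5-[(tert-butyldimethylsilyl)oxy]-6-hydroxycyclohexa-1,3-dien-1-yl]methyl benzoate | O=C(OCC1=CC=C[C@H](O[Si](C)(C)C(C)(C)C)[C@H]1O)c2ccccc2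
F7 | step 5 | [(1R,2R,3S,6S)-3-[(tert-butyldimethylsilyl)oxy]-2-hydroxy-7-oxabicyclo[4.1.0]hept-4-en-1-yl]methyl benzoate | O=C(OC[C@]12O[C@H]1C=C[C@H](O[Si](C)(C)C(C)(C)C)[C@H]2O)c3ccccc3
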